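**Plan** (C1–C15 numbered along the chain from the alkyne terminus; the ring oxygen joins C6 and C12)

- Retrosynthesis: the C9–Cl bond is cut and O is joined to C9 instead; O–C12 and C13–Br are then cut back to an (E)-C12=C13 alkene. This leaves ring A (O, C6, C7, C8, C9), an all-cis 2,3,5-trisubstituted tetrahydrofuran carrying the C10 acetate. Further cuts are C3=C4 (Peterson), C5–C6/O–C6 (Wittig, oxa-Michael) and C11–C12 (epoxide opening).
- Enabling feature: the ring oxygen and C9 are 1,5-related through C6–C7–C8, so a five-membered ring A can be drawn inside the oxocane. The trans C9–Cl/C10–OAc pair is the signature of an acyloxonium opening, and the anti O–C12/C13–Br pair that of a bromonium opening.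
- Forward: D-glucose C1–C6 become C6–C11 and its furanose ring is ring A, kept to the end and then sacrificed. But-1-yne gives C12–C15, a Wittig reagent C4–C5, a bis-silyl propyne C1–C3. In the last step ring B (O, C9–C12) and a dioxolanylium ring form transiently while the C9–O bond breaks to give the eight-membered ring.
- Stereochemistry: C9 from glucose C4; C7 from glucose C2 with inversion (Cl); C10 from glucose C5 with inversion (epoxide); C6 by oxa-Michael addition anti to C7–O; Z-C3=C4 by Peterson olefination; C12, C13 and the C9–Cl bond in the key step.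

Key step: step 16

Assumption: the conjugated terminal enyne is taken to be much less nucleophilic towards the bromonium donor than the isolated (E)-dialkyl alkene, so it can be present in the last step.

**Step 1**
Reactants: 1 1,2:5,6-di-O-isopropylidene-α-D-glucofuranose
Product: 3 1,2:5,6-di-O-isopropylidene-3-O-[(methylsulfanyl)carbonothioyl]-α-D-glucofuranose, via sodium xanthate salt 2 (not isolated)
Conditions: NaH, imidazole (cat.), THF, 0 °C; CS2; then MeI, rt
Reagents that add atoms: carbon disulfide S=C=S; iodomethane CI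
Why: Xanthate formation (first half of a Barton–McCombie deoxygenation), in which the C3 alkoxide adds to CS2 and the dithiocarbonate salt is S-methylated without touching any stereocentre.

**Step 2**
Reactants: 3 1,2:5,6-di-O-isopropylidene-3-O-[(methylsulfanyl)carbonothioyl]-α-D-glucofuranose
Product: 4 3-deoxy-1,2:5,6-di-O-isopropylidene-α-D-ribo-hexofuranose
Conditions: Bu3SnH, AIBN (cat.), toluene, 110 °C
Reagents that add atoms: none
Why: Barton–McCombie radical deoxygenation, in which the stannyl radical adds to the thiocarbonyl group and the released secondary radical is reduced by Bu3SnH, removing the one glucose stereocentre (future C8) the target does not need.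

**Step 3**
Reactants: 4 3-deoxy-1,2:5,6-di-O-isopropylidene-α-D-ribo-hexofuranose
Product: 5 3-deoxy-1,2-O-isopropylidene-α-D-ribo-hexofuranose
Conditions: AcOH/H2O (7:3), rt
Reagents that add atoms: none
Why: Selective acetal hydrolysis, since the monocyclic terminal acetonide is cleaved far faster than the cis-fused 1,2-acetonide and the oxygen of water leaves in acetone.

**Step 4**
Reactants: 5 3-deoxy-1,2-O-isopropylidene-α-D-ribo-hexofuranose
Product: 7 6-O-benzoyl-3-deoxy-1,2-O-isopropylidene-5-O-methanesulfonyl-α-D-ribo-hexofuranose, via primary benzoate 6 (not isolated)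
Conditions: PhCOCl (1.05 equiv), pyridine, CH2Cl2, −30 °C; then CH3SO2Cl, 0 °C → rt
Reagents that add atoms: benzoyl chloride O=C(Cl)c1ccccc1; methanesulfonyl chloride CS(Cl)(=O)=O
Why: Regioselective acylation then sulfonylation, in which the primary hydroxyl is benzoylated at low temperature and the remaining secondary hydroxyl is mesylated in the same flask.

**Step 5**
Reactants: 7 6-O-benzoyl-3-deoxy-1,2-O-isopropylidene-5-O-methanesulfonyl-α-D-ribo-hexofuranose
Product: 9 5,6-anhydro-3-deoxy-1,2-O-isopropylidene-β-L-lyxo-hexofuranose, via hydroxy mesylate 8 (not isolated)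
Conditions: NaOMe, MeOH/CH2Cl2, 0 °C → rt
Reagents that add atoms: none
Why: Transesterification followed by intramolecular Williamson (3-exo-tet) epoxide closure, in which the freed primary alkoxide displaces the mesylate with inversion and so converts the D-gluco centre into the configuration needed for C10 (S).

**Step 6**
Reactants: 9 5,6-anhydro-3-deoxy-1,2-O-isopropylidene-β-L-lyxo-hexofuranose; 10 but-1-yne
Product: 11 (1S)-1-[(3aR,5S,6aR)-2,2-dimethyltetrahydrofuro[2,3-d][1,3]dioxol-5-yl]hex-3-yn-1-ol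
Conditions: 10, n-BuLi, THF, −78 °C; BF3·OEt2; then 9, −78 °C; aq. NH4Cl
Reagents that add atoms: none
Why: BF3-assisted opening of a terminal epoxide by a lithium acetylide at the unsubstituted carbon, which forms C11–C12 and leaves the C10 carbinol configuration untouched.

**Step 7**
Reactants: 11 (1S)-1-[(3aR,5S,6aR)-2,2-dimethyltetrahydrofuro[2,3-d][1,3]dioxol-5-yl]hex-3-yn-1-ol
Product: 12 (1S,3E)-1-[(3aR,5S,6aR)-2,2-dimethyltetrahydrofuro[2,3-d][1,3]dioxol-5-yl]hex-3-en-1-ol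
Conditions: Na, NH3 (l), THF, −78 → −33 °C; then NH4Cl
Reagents that add atoms: none
Why: Dissolving-metal reduction of an internal alkyne, which should give the (E)-alkene through the trans vinyl radical anion while the acetal and the free alcohol are inert.

**Step 8**
Reactants: 12 (1S,3E)-1-[(3aR,5S,6aR)-2,2-dimethyltetrahydrofuro[2,3-d][1,3]dioxol-5-yl]hex-3-en-1-ol
Product: 13 tert-butyl{[(1S,3E)-1-[(3aR,5S,6aR)-2,2-dimethyltetrahydrofuro[2,3-d][1,3]dioxol-5-yl]hex-3-en-1-yl]oxy}diphenylsilane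
Conditions: t-BuPh2SiCl, imidazole, DMAP (cat.), DMF, 40 °C
Reagents that add atoms: tert-butyl(chloro)diphenylsilane CC(C)(C)[Si](Cl)(c1ccccc1)c1ccccc1
Why: Silylation of the C10 hydroxyl with a bulky, acid-stable, non-participating group, so that only the C9 oxygen can cyclise in step 10.

**Step 9**
Reactants: 13 tert-butyl{[(1S,3E)-1-[(3aR,5S,6aR)-2,2-dimethyltetrahydrofuro[2,3-d][1,3]dioxol-5-yl]hex-3-en-1-yl]oxy}diphenylsilane
Product: 14 (3R,5S)-5-[(1S,3E)-1-{[tert-butyl(diphenyl)silyl]oxy}hex-3-en-1-yl]oxolane-2,3-diol (anomeric mixture)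
Conditions: CF3CO2H/H2O (4:1), 0 °C → rt
Reagents that add atoms: none
Why: Acid hydrolysis of the 1,2-O-isopropylidene acetal, which frees the lactol (masked C6 aldehyde) and the C7 hydroxyl while the silyl ether and the E-alkene should tolerate cold aqueous acid.

**Step 10**
Reactants: 14 (3R,5S)-5-[(1S,3E)-1-{[tert-butyl(diphenyl)silyl]oxy}hex-3-en-1-yl]oxolane-2,3-diol; 15 ethyl (triphenyl-λ5-phosphanylidene)acetate
Product: 17 ethyl 2-[(2S,3R,5S)-5-[(1S,3E)-1-{[tert-butyl(diphenyl)silyl]oxy}hex-3-en-1-yl]-3-hydroxyoxolan-2-yl]acetate, via open-chain enoate 16 (not isolated)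
Conditions: toluene, 80 °C; then DBU (0.2 equiv), rt
Reagents that add atoms: none
Why: Wittig olefination of the open-chain aldehyde followed by 5-exo-trig oxa-Michael addition of the C9 hydroxyl re-closes ring A, and attack anti to the allylic C7–O bond (Felkin–Anh-type, also the more stable 2,3-trans arrangement) should set C6 (S) with the ester arm cis to the C9 arm.

**Step 11**
Reactants: 17 ethyl 2-[(2S,3R,5S)-5-[(1S,3E)-1-{[tert-butyl(diphenyl)silyl]oxy}hex-3-en-1-yl]-3-hydroxyoxolan-2-yl]acetate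
Product: 18 2-[(2S,3R,5S)-5-[(1S,3E)-1-{[tert-butyl(diphenyl)silyl]oxy}hex-3-en-1-yl]-3-hydroxyoxolan-2-yl]acetaldehyde
Conditions: i-Bu2AlH (2.2 equiv), CH2Cl2, −78 °C; aq. potassium sodium tartrate
Reagents that add atoms: none
Why: Partial reduction of an ester, in which the tetrahedral aluminium hemiacetal persists at −78 °C and releases the aldehyde only on work-up.

**Step 12**
Reactants: 18 2-[(2S,3R,5S)-5-[(1S,3E)-1-{[tert-butyl(diphenyl)silyl]oxy}hex-3-en-1-yl]-3-hydroxyoxolan-2-yl]acetaldehyde; 19 1,3-bis(triisopropylsilyl)prop-1-yne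
Product: 21 (2S,3R,5S)-5-[(1S,3E)-1-{[tert-butyl(diphenyl)silyl]oxy}hex-3-en-1-yl]-2-[(2Z)-5-(triisopropylsilyl)pent-2-en-4-yn-1-yl]oxolan-3-ol, via β-silyl alkoxide 20 (not isolated)
Conditions: 19, n-BuLi (2.2 equiv each), THF, −78 °C; then 18, −78 °C → rt; aq. NH4Cl
Reagents that add atoms: none
Why: Peterson olefination with the lithiated bis-silyl propyne, whose bulky silyl groups favour the adduct that gives the (Z)-enyne on syn elimination, one extra equivalent of anion covering the free C7 hydroxyl.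

**Step 13**
Reactants: 21 (2S,3R,5S)-5-[(1S,3E)-1-{[tert-butyl(diphenyl)silyl]oxy}hex-3-en-1-yl]-2-[(2Z)-5-(triisopropylsilyl)pent-2-en-4-yn-1-yl]oxolan-3-ol
Product: 23 tert-butyl{[(1S,3E)-1-[(2S,4S,5S)-4-chloro-5-[(2Z)-5-(triisopropylsilyl)pent-2-en-4-yn-1-yl]oxolan-2-yl]hex-3-en-1-yl]oxy}diphenylsilane, via secondary triflate 22 (not isolated)
Conditions: (CF3SO2)2O, 2,6-lutidine, CH2Cl2, −78 °C; then n-Bu4NCl, −78 → 0 °C
Reagents that add atoms: tetrabutylammonium chloride CCCC[N+](CCCC)(CCCC)CCCC.[Cl-]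
Why: Sulfonylation then SN2 displacement by chloride with inversion converts the (7R)-alcohol (trans to the C6 arm) into the (7S)-chloride (cis), the bulky silyl ether and the hydrocarbon side chains offering no neighbouring-group pathway.

**Step 14**
Reactants: 23 tert-butyl{[(1S,3E)-1-[(2S,4S,5S)-4-chloro-5-[(2Z)-5-(triisopropylsilyl)pent-2-en-4-yn-1-yl]oxolan-2-yl]hex-3-en-1-yl]oxy}diphenylsilane
Product: 24 (1S,3E)-1-[(2S,4S,5S)-4-chloro-5-[(2Z)-pent-2-en-4-yn-1-yl]oxolan-2-yl]hex-3-en-1-ol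
Conditions: n-Bu4NF (3 equiv), THF, 0 °C → rt
Reagents that add atoms: none
Why: Fluoride-mediated desilylation removes the O-silyl ether and the alkynyl silane together, and the secondary chloride should not be displaced or eliminated at this temperature.

**Step 15**
Reactants: 24 (1S,3E)-1-[(2S,4S,5S)-4-chloro-5-[(2Z)-pent-2-en-4-yn-1-yl]oxolan-2-yl]hex-3-en-1-ol
Product: 25 (1S,3E)-1-[(2S,4S,5S)-4-chloro-5-[(2Z)-pent-2-en-4-yn-1-yl]oxolan-2-yl]hex-3-en-1-yl acetate
Conditions: Ac2O, pyridine, DMAP (cat.), CH2Cl2, 0 °C → rt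
Reagents that add atoms: acetic anhydride CC(=O)OC(C)=O
Why: DMAP-catalysed acylation installs the C10 acetate, which is both a group of the target and the internal nucleophile of step 16.

**Step 16**
Reactants: 25 (1S,3E)-1-[(2S,4S,5S)-4-chloro-5-[(2Z)-pent-2-en-4-yn-1-yl]oxolan-2-yl]hex-3-en-1-yl acetate
Product: 29 (2R,4S,5S,7S,8S)-2-[(1S)-1-bromopropyl]-5,7-dichloro-8-[(2Z)-pent-2-en-4-yn-1-yl]oxocan-4-yl acetate, via bromonium ion 26 (not isolated), via bicyclic oxonium ion 27 (not isolated), via dioxolanylium ion 28 (not isolated)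
Conditions: Et2SBr·SbCl5Br (1.0 equiv), MeNO2, −25 °C, 10 min; then n-Bu4NCl (5 equiv), −25 °C → rt
Reagents that add atoms: bromodiethylsulfonium bromopentachloroantimonate CC[S+](Br)CC.Cl[Sb-](Cl)(Cl)(Cl)(Cl)Br; tetrabutylammonium chloride CCCC[N+](CCCC)(CCCC)CCCC.[Cl-]
Why: Proposed new method: the bromonium ion 26, formed reversibly on the (E)-alkene, is opened at C12 by the ring-A oxygen to the cis-fused 1-oxoniabicyclo[3.3.0]octane 27; its bridgehead C9–O bond is then cut from the rear by the carbonyl oxygen of the C10 acetate, and the resulting dioxolan-2-ylium ion 28 is opened at C9 by chloride, leaving the acetate on C10. The closest known reactions are the bromonium-induced tetrahydrofuran-to-oxocane ring expansion terminated by a neighbouring carbonate and the opening of 2-methyl-1,3-dioxolan-2-ylium ions by halide to trans-halohydrin acetates; merging them with chloride as terminator is new. Ring B (O, C9–C12) closes 5-exo on the bromonium ion and the dioxolanylium ring closes 5-exo-tet at C9, both transient, so the eight-membered ring arises by expansion of the bicycle and not by end-to-end cyclisation. C13 follows from anti addition across the E-alkene, C12 from closure with the bromopropyl arm on the convex face of the bicycle (the concave face is blocked by the C5 methylene on C6 of the all-cis ring A), and C9 keeps its configuration through two inversions, which places chlorine trans to the acetate. The step needs three selectivities: the dialkyl E-alkene over the deactivated enyne (only it has a 5-exo internal nucleophile); cleavage at the bridgehead C9 and not at C6 or C12 (enforced by the acetate tether, both other carbons carrying β-halogens); and chloride attack at C9 and not C10 (the open face of C10 is screened by the 1,3-cis bromopropyl group on C12, that of C9 faces only H7). Chloride is added only after the bromonium donor is consumed, so that no BrCl adds to the alkene.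

**Compound list**

1 | 1,2:5,6-di-O-isopropylidene-α-D-glucofuranose (diacetone-D-glucose) | CC1(C)O[C@H]2O[C@H]([C@H]3COC(C)(C)O3)[C@H](O)[C@H]2O1 | starting material
2 | sodium O-(1,2:5,6-di-O-isopropylidene-α-D-glucofuranos-3-yl) carbonodithioate | CC1(C)O[C@H]2O[C@H]([C@H]3COC(C)(C)O3)[C@H](OC(=S)[S-])[C@H]2O1.[Na+] | intermediate
3 | 1,2:5,6-di-O-isopropylidene-3-O-[(methylsulfanyl)carbonothioyl]-α-D-glucofuranose | CC1(C)O[C@H]2O[C@H]([C@H]3COC(C)(C)O3)[C@H](OC(=S)SC)[C@H]2O1 | intermediate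
4 | 3-deoxy-1,2:5,6-di-O-isopropylidene-α-D-ribo-hexofuranose | CC1(C)O[C@H]2O[C@H]([C@H]3COC(C)(C)O3)C[C@H]2O1 | intermediate
5 | 3-deoxy-1,2-O-isopropylidene-α-D-ribo-hexofuranose | CC1(C)O[C@H]2O[C@H]([C@H](O)CO)C[C@H]2O1 | intermediate
6 | 6-O-benzoyl-3-deoxy-1,2-O-isopropylidene-α-D-ribo-hexofuranose | CC1(C)O[C@H]2O[C@H]([C@H](O)COC(=O)c3ccccc3)C[C@H]2O1 | intermediate
7 | 6-O-benzoyl-3-deoxy-1,2-O-isopropylidene-5-O-methanesulfonyl-α-D-ribo-hexofuranose | CC1(C)O[C@H]2O[C@H]([C@H](OS(C)(=O)=O)COC(=O)c3ccccc3)C[C@H]2O1 | intermediate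
8 | 3-deoxy-1,2-O-isopropylidene-5-O-methanesulfonyl-α-D-ribo-hexofuranose | CC1(C)O[C@H]2O[C@H]([C@H](OS(C)(=O)=O)CO)C[C@H]2O1 | intermediate
9 | 5,6-anhydro-3-deoxy-1,2-O-isopropylidene-β-L-lyxo-hexofuranose, i.e. (3aR,5S,6aR)-2,2-dimethyl-5-[(2S)-oxiran-2-yl]tetrahydrofuro[2,3-d][1,3]dioxole | CC1(C)O[C@H]2O[C@H]([C@@H]3CO3)C[C@H]2O1 | intermediate
10 | but-1-yne | CCC#C | starting material
11 | (1S)-1-[(3aR,5S,6aR)-2,2-dimethyltetrahydrofuro[2,3-d][1,3]dioxol-5-yl]hex-3-yn-1-ol | CC1(C)O[C@H]2O[C@H]([C@@H](O)CC#CCC)C[C@H]2O1 | intermediate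
12 | (1S,3E)-1-[(3aR,5S,6aR)-2,2-dimethyltetrahydrofuro[2,3-d][1,3]dioxol-5-yl]hex-3-en-1-ol | CC1(C)O[C@H]2O[C@H]([C@@H](O)C/C=C/CC)C[C@H]2O1 | intermediate
13 | tert-butyl{[(1S,3E)-1-[(3aR,5S,6aR)-2,2-dimethyltetrahydrofuro[2,3-d][1,3]dioxol-5-yl]hex-3-en-1-yl]oxy}diphenylsilane | CC1(C)O[C@H]2O[C@H]([C@@H](O[Si](c3ccccc3)(c3ccccc3)C(C)(C)C)C/C=C/CC)C[C@H]2O1 | intermediate
14 | (3R,5S)-5-[(1S,3E)-1-{[tert-butyl(diphenyl)silyl]oxy}hex-3-en-1-yl]oxolane-2,3-diol (anomeric mixture) | OC1O[C@H]([C@@H](O[Si](c2ccccc2)(c2ccccc2)C(C)(C)C)C/C=C/CC)C[C@H]1O | intermediate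
15 | ethyl (triphenyl-λ5-phosphanylidene)acetate | CCOC(=O)C=P(c1ccccc1)(c1ccccc1)c1ccccc1 | starting material
16 | ethyl (2E,4R,6S,7S,9E)-7-{[tert-butyl(diphenyl)silyl]oxy}-4,6-dihydroxydodeca-2,9-dienoate | CCOC(=O)/C=C/[C@H](O)C[C@H](O)[C@@H](O[Si](c1ccccc1)(c1ccccc1)C(C)(C)C)C/C=C/CC | intermediate
17 | ethyl 2-[(2S,3R,5S)-5-[(1S,3E)-1-{[tert-butyl(diphenyl)silyl]oxy}hex-3-en-1-yl]-3-hydroxyoxolan-2-yl]acetate | CCOC(=O)C[C@@H]1O[C@H]([C@@H](O[Si](c2ccccc2)(c2ccccc2)C(C)(C)C)C/C=C/CC)C[C@H]1O | intermediate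
18 | 2-[(2S,3R,5S)-5-[(1S,3E)-1-{[tert-butyl(diphenyl)silyl]oxy}hex-3-en-1-yl]-3-hydroxyoxolan-2-yl]acetaldehyde | O=CC[C@@H]1O[C@H]([C@@H](O[Si](c2ccccc2)(c2ccccc2)C(C)(C)C)C/C=C/CC)C[C@H]1O | intermediate
19 | 1,3-bis(triisopropylsilyl)prop-1-yne | CC(C)[Si](C#CC[Si](C(C)C)(C(C)C)C(C)C)(C(C)C)C(C)C | starting material
20 | dilithium β-silyl alkoxide formed from 18 and lithiated 19 (new carbinol and silyl-bearing centres undefined) | CC(C)[Si](C#CC(C([O-])C[C@@H]1O[C@H]([C@@H](O[Si](c2ccccc2)(c2ccccc2)C(C)(C)C)C/C=C/CC)C[C@H]1[O-])[Si](C(C)C)(C(C)C)C(C)C)(C(C)C)C(C)C.[Li+].[Li+] | intermediate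
21 | (2S,3R,5S)-5-[(1S,3E)-1-{[tert-butyl(diphenyl)silyl]oxy}hex-3-en-1-yl]-2-[(2Z)-5-(triisopropylsilyl)pent-2-en-4-yn-1-yl]oxolan-3-ol | CC(C)[Si](C#C/C=C\C[C@@H]1O[C@H]([C@@H](O[Si](c2ccccc2)(c2ccccc2)C(C)(C)C)C/C=C/CC)C[C@H]1O)(C(C)C)C(C)C | intermediate
22 | (2S,3R,5S)-5-[(1S,3E)-1-{[tert-butyl(diphenyl)silyl]oxy}hex-3-en-1-yl]-2-[(2Z)-5-(triisopropylsilyl)pent-2-en-4-yn-1-yl]oxolan-3-yl trifluoromethanesulfonate | CC(C)[Si](C#C/C=C\C[C@@H]1O[C@H]([C@@H](O[Si](c2ccccc2)(c2ccccc2)C(C)(C)C)C/C=C/CC)C[C@H]1OS(=O)(=O)C(F)(F)F)(C(C)C)C(C)C | intermediate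
23 | tert-butyl{[(1S,3E)-1-[(2S,4S,5S)-4-chloro-5-[(2Z)-5-(triisopropylsilyl)pent-2-en-4-yn-1-yl]oxolan-2-yl]hex-3-en-1-yl]oxy}diphenylsilane | CC(C)[Si](C#C/C=C\C[C@@H]1O[C@H]([C@@H](O[Si](c2ccccc2)(c2ccccc2)C(C)(C)C)C/C=C/CC)C[C@@H]1Cl)(C(C)C)C(C)C | intermediate
24 | (1S,3E)-1-[(2S,4S,5S)-4-chloro-5-[(2Z)-pent-2-en-4-yn-1-yl]oxolan-2-yl]hex-3-en-1-ol | C#C/C=C\C[C@@H]1O[C@H]([C@@H](O)C/C=C/CC)C[C@@H]1Cl | intermediate
25 | (1S,3E)-1-[(2S,4S,5S)-4-chloro-5-[(2Z)-pent-2-en-4-yn-1-yl]oxolan-2-yl]hex-3-en-1-yl acetate | C#C/C=C\C[C@@H]1O[C@H]([C@@H](OC(C)=O)C/C=C/CC)C[C@@H]1Cl | intermediate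
26 | trans-bromonium ion of 25 at C12–C13 (bromine on the face that leads to 12R,13S) | C#C/C=C\C[C@@H]1O[C@H]([C@@H](OC(C)=O)C[C@@H]2[Br+][C@H]2CC)C[C@@H]1Cl | intermediate
27 | cis-fused 1-oxoniabicyclo[3.3.0]octane with O bonded to C6, C9 and C12 (rings A and B; bromopropyl arm on the convex face) | C#C/C=C\C[C@H]1[C@@H](Cl)C[C@H]2[C@@H](OC(C)=O)C[C@H]([C@@H](Br)CC)[O+]12 | intermediate
28 | oxocane with a cis-fused 2-methyl-1,3-dioxolan-2-ylium ring across C9 and C10 | C#C/C=C\C[C@@H]1O[C@@H]([C@@H](Br)CC)C[C@@H]2OC(C)=[O+][C@@H]2C[C@@H]1Cl | intermediate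
29 | (2R,4S,5S,7S,8S)-2-[(1S)-1-bromopropyl]-5,7-dichloro-8-[(2Z)-pent-2-en-4-yn-1-yl]oxocan-4-yl acetate | C#C/C=C\C[C@@H]1O[C@@H]([C@@H](Br)CC)C[C@H](OC(C)=O)[C@@H](Cl)C[C@@H]1Cl | target

**Totals**

Total step count: 16. Longest linear sequence: 16 steps (from 1; compounds 10, 15 and 19 are bought).

**Steps most likely to fail**

Step 16. The cascade may leave the intended path in three ways: halide may capture the oxonium ion before the acetate has relayed; the dioxolanylium ion may be opened at C10 instead of C9; or the bromonium donor may attack the enyne. The fallback replaces the chloride-terminated cascade by the known carbonate-terminated ring expansion and makes the C9–Cl bond separately. It sets out from alcohol 24, which is converted (Boc2O, DMAP, MeCN) into (1S,3E)-1-[(2S,4S,5S)-4-chloro-5-[(2Z)-pent-2-en-4-yn-1-yl]oxolan-2-yl]hex-3-en-1-yl tert-butyl carbonate F1. Treatment with Et2SBr·SbCl5Br in MeNO2 at −25 °C should give, with loss of the tert-butyl group, the oxocane cis-carbonate (2R,4S,5R,7S,8S)-2-[(1S)-1-bromopropyl]-7-chloro-8-[(2Z)-pent-2-en-4-yn-1-yl]oxocane-4,5-diyl carbonate F2. Methanolysis (K2CO3, MeOH, 0 °C) gives the cis-diol (2R,4S,5R,7S,8S)-2-[(1S)-1-bromopropyl]-7-chloro-8-[(2Z)-pent-2-en-4-yn-1-yl]oxocane-4,5-diol F3. The C10 hydroxyl is the less hindered one, because the C9 hydroxyl is 1,3-syn to the C7 chlorine, so acetylation with one equivalent of Ac2O (2,4,6-collidine, −40 °C) should give (2R,4S,5R,7S,8S)-2-[(1S)-1-bromopropyl]-7-chloro-5-hydroxy-8-[(2Z)-pent-2-en-4-yn-1-yl]oxocan-4-yl acetate F4. An Appel-type chlorination (CCl4, P(n-C8H17)3, toluene, 60 °C) then inverts C9, where the cis acetate cannot participate, and the route comes back at 29.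

Step 13. Chloride must enter ring A on the face that carries both side arms, so E2 elimination to a dihydrofuran or a sluggish substitution may take over. The fallback sets the C7 configuration by hydride delivery and forms the C–Cl bond with retention. It sets out from alcohol 21, which is oxidised (Dess–Martin periodinane, NaHCO3, CH2Cl2) to (2S,5S)-5-[(1S,3E)-1-{[tert-butyl(diphenyl)silyl]oxy}hex-3-en-1-yl]-2-[(2Z)-5-(triisopropylsilyl)pent-2-en-4-yn-1-yl]oxolan-3-one F5. Reduction with Li[HB(s-Bu)3] (THF, −78 °C) from the open face anti to both arms should give the all-cis alcohol (2S,3S,5S)-5-[(1S,3E)-1-{[tert-butyl(diphenyl)silyl]oxy}hex-3-en-1-yl]-2-[(2Z)-5-(triisopropylsilyl)pent-2-en-4-yn-1-yl]oxolan-3-ol F6. Stereoretentive deoxychlorination through the chlorosulfite (SOCl2, then TiCl4 cat., CH2Cl2, 0 °C, front-side delivery of chloride) comes back to the route at 23.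

Step 10. The oxa-Michael closure may show poor facial selectivity at C6, and the unwanted 6-epimer can drain away by lactonisation onto the C7 hydroxyl. The fallback sets C6 by hydride addition to an oxocarbenium ion instead. It sets out from lactol 14, which is oxidised chemoselectively (Ag2CO3 on Celite, toluene, 80 °C) to (3R,5S)-5-[(1S,3E)-1-{[tert-butyl(diphenyl)silyl]oxy}hex-3-en-1-yl]-3-hydroxyoxolan-2-one F7. Addition of LiCH2CO2Et (from EtOAc and LiN(i-Pr)2, 2.2 equiv, THF, −78 °C) gives the hemiketal ethyl 2-[(3R,5S)-5-[(1S,3E)-1-{[tert-butyl(diphenyl)silyl]oxy}hex-3-en-1-yl]-2,3-dihydroxyoxolan-2-yl]acetate F8. Ionic reduction (Et3SiH, BF3·OEt2, CH2Cl2/MeCN, −40 °C) should deliver hydride cis to the C7 oxygen and anti to the C9 arm, which places the ester arm trans to C7–O and cis to the C9 arm, and the route comes back at 17.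

**Further compounds**

F1 | step 16 | (1S,3E)-1-[(2S,4S,5S)-4-chloro-5-[(2Z)-pent-2-en-4-yn-1-yl]oxolan-2-yl]hex-3-en-1-yl tert-butyl carbonate | C#C/C=C\C[C@@H]1O[C@H]([C@@H](OC(=O)OC(C)(C)C)C/C=C/CC)C[C@@H]1Cl
F2 | step 16 | (2R,4S,5R,7S,8S)-2-[(1S)-1-bromopropyl]-7-chloro-8-[(2Z)-pent-2-en-4-yn-1-yl]oxocane-4,5-diyl carbonate | C#C/C=C\C[C@@H]1O[C@@H]([C@@H](Br)CC)C[C@@H]2OC(=O)O[C@@H]2C[C@@H]1Cl
F3 | step 16 | (2R,4S,5R,7S,8S)-2-[(1S)-1-bromopropyl]-7-chloro-8-[(2Z)-pent-2-en-4-yn-1-yl]oxocane-4,5-diol | C#C/C=C\C[C@@H]1O[C@@H]([C@@H](Br)CC)C[C@H](O)[C@H](O)C[C@@H]1Cl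
F4 | step 16 | (2R,4S,5R,7S,8S)-2-[(1S)-1-bromopropyl]-7-chloro-5-hydroxy-8-[(2Z)-pent-2-en-4-yn-1-yl]oxocan-4-yl acetate | C#C/C=C\C[C@@H]1O[C@@H]([C@@H](Br)CC)C[C@H](OC(C)=O)[C@H](O)C[C@@H]1Cl
F5 | step 13 | (2S,5S)-5-[(1S,3E)-1-{[tert-butyl(diphenyl)silyl]oxy}hex-3-en-1-yl]-2-[(2Z)-5-(triisopropylsilyl)pent-2-en-4-yn-1-yl]oxolan-3-one | CC(C)[Si](C#C/C=C\C[C@@H]1O[C@H]([C@@H](O[Si](c2ccccc2)(c2ccccc2)C(C)(C)C)C/C=C/CC)CC1=O)(C(C)C)C(C)C
F6 | step 13 | (2S,3S,5S)-5-[(1S,3E)-1-{[tert-butyl(diphenyl)silyl]oxy}hex-3-en-1-yl]-2-[(2Z)-5-(triisopropylsilyl)pent-2-en-4-yn-1-yl]oxolan-3-ol | CC(C)[Si](C#C/C=C\C[C@@H]1O[C@H]([C@@H](O[Si](c2ccccc2)(c2ccccc2)C(C)(C)C)C/C=C/CC)C[C@@H]1O)(C(C)C)C(C)C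
F7 | step 10 | (3R,5S)-5-[(1S,3E)-1-{[tert-butyl(diphenyl)silyl]oxy}hex-3-en-1-yl]-3-hydroxyoxolan-2-one | O=C1O[C@H]([C@@H](O[Si](c2ccccc2)(c2ccccc2)C(C)(C)C)C/C=C/CC)C[C@H]1O
F8 | step 10 | ethyl 2-[(3R,5S)-5-[(1S,3E)-1-{[tert-butyl(diphenyl)silyl]oxy}hex-3-en-1-yl]-2,3-dihydroxyoxolan-2-yl]acetate (anomeric mixture) | CCOC(=O)CC1(O)O[C@H]([C@@H](O[Si](c2ccccc2)(c2ccccc2)C(C)(C)C)C/C=C/CC)C[C@H]1O
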